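## Retrosynthetic overview

1. Last C–C bond: the C(=O)–Cα bond of the β,γ-unsaturated ketone, formed by acylating a lithiated (Z)-allylic sulfone (arene half, 14 skeletal heavy atoms) with a bicyclic δ-lactone (cyclopentane half, 18 skeletal heavy atoms). Desulfonylation, allylic oxidation and deprotection follow.
2. δ-Lactone ⇐ (1R,2R)-cyclopentane aldehyde ester + E-alkenyllithium from 2-methylbut-3-yn-2-ol (addition, then lactonisation).
3. Aldehyde ester ⇐ ozonolysis of a silyl enol ether made by chiral-lithium-amide desymmetrisation of meso cis-1,5-dimethylbicyclo[3.3.0]octan-3-one; this fixes both quaternary centres.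
4. Meso ketone ⇐ dichloroketene [2+2] on 1,2-dimethylcyclopentene, CH2N2 ring expansion, dechlorination. Ring order: the cyclopentane and the arene are bought; the cyclobutanone, then the second five-membered ring (cleaved by ozone), then the δ-lactone (opened in the coupling) are temporary.
5. Sulfone ⇐ Z-selective Wittig of a 2-arylethyl ylide with silyloxyacetone; aryl bromide from o-cresol (ortho-bromination, para-oxidation, MOM protection).

Assumption: the sense of induction in step 4 is taken by analogy with lithium bis(1-phenylethyl)amide deprotonations of 4-substituted cyclohexanones; if enol silane 8 proves antipodal, the (R,R)-amine is used with nothing else changed. 1,2-Dimethylcyclopentene is taken as a catalogue chemical.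

## Route

**Step 1**
Reactants: 1 1,2-dimethylcyclopentene; 2 trichloroacetyl chloride
Product: 4 cis-7,7-dichloro-1,5-dimethylbicyclo[3.2.0]heptan-6-one (racemic), via dichloroketene 3 (not isolated)
Conditions: Zn–Cu couple, POCl3, Et2O, reflux, slow addition of 2
Reagents that add atoms: none
Why: Zinc dechlorination of 2 gives dichloroketene, which undergoes a [2+2] cycloaddition with the electron-rich tetrasubstituted alkene; addition is suprafacial on the alkene, so the two new quaternary carbons carry cis methyl groups.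

**Step 2**
Reactants: 4 cis-7,7-dichloro-1,5-dimethylbicyclo[3.2.0]heptan-6-one
Product: 5 cis-2,2-dichloro-1,5-dimethylbicyclo[3.3.0]octan-3-one (racemic)
Conditions: CH2N2, Et2O/MeOH, 0 °C → rt
Reagents that add atoms: diazomethane, C=[N+]=[N-]
Why: Diazomethane ring expansion of an α,α-dichlorocyclobutanone (Tiffeneau–Demjanov type) inserts CH2 on the side remote from CCl2, the non-chlorinated α-carbon migrating with retention.

**Step 3**
Reactants: 5 cis-2,2-dichloro-1,5-dimethylbicyclo[3.3.0]octan-3-one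
Product: 6 cis-1,5-dimethylbicyclo[3.3.0]octan-3-one (meso)
Conditions: Zn dust, AcOH, 70 °C
Reagents that add atoms: none
Why: Reductive dechlorination of the α,α-dichloro ketone by zinc in acetic acid gives the ketone, which is meso because its two α-methylene arms are mirror-related.

**Step 4**
Reactants: 6 cis-1,5-dimethylbicyclo[3.3.0]octan-3-one
Product: 8 (1S,5R)-1,5-dimethyl-3-(trimethylsilyloxy)bicyclo[3.3.0]oct-2-ene, via lithium enolate 7 (not isolated)
Conditions: bis[(S)-1-phenylethyl]amine, n-BuLi, LiCl, THF, −78 °C; TMSCl, then 6, −100 → −78 °C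
Reagents that add atoms: chlorotrimethylsilane, C[Si](C)(C)Cl
Why: Enantiotopic-group-selective deprotonation by a chiral lithium amide (Simpkins–Koga desymmetrisation) with in situ silylation; choosing which α-CH2 becomes the enol carbon fixes the absolute configuration of both quaternary centres at once.

**Step 5**
Reactants: 8 (1S,5R)-1,5-dimethyl-3-(trimethylsilyloxy)bicyclo[3.3.0]oct-2-ene
Product: 10 methyl 2-[(1R,2R)-2-formyl-1,2-dimethylcyclopentyl]acetate, via aldehyde acid 9 (not isolated)
Conditions: O3, CH2Cl2, −78 °C; Me2S, −78 °C → rt; aqueous wash; crude acid + CH2N2, Et2O, 0 °C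
Reagents that add atoms: ozone, [O-][O+]=O; diazomethane, C=[N+]=[N-]
Why: Ozonolysis of the enol ether C=C with reductive work-up leaves an aldehyde on one quaternary carbon and a silyl ester (acid after the wash) on the CH2 arm, and diazomethane O-methylates the acid; no stereocentre is touched.

**Step 6**
Reactants: 11 2-methylbut-3-yn-2-ol
Product: 12 triethyl[(2-methylbut-3-yn-2-yl)oxy]silane
Conditions: Et3SiCl, imidazole, DMAP (cat.), DMF, rt
Reagents that add atoms: chlorotriethylsilane, CC[Si](Cl)(CC)CC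
Why: Silylation of the tertiary propargylic alcohol masks the OH against the organolithium steps that follow.

**Step 7**
Reactants: 12 triethyl[(2-methylbut-3-yn-2-yl)oxy]silane
Product: 13 (E)-tributyl[3-methyl-3-(triethylsilyloxy)but-1-en-1-yl]stannane
Conditions: Bu3SnH, PdCl2(PPh3)2 (2 mol %), THF, 0 °C → rt
Reagents that add atoms: tributyltin hydride, CCCC[SnH](CCCC)CCCC
Why: Palladium-catalysed syn-hydrostannation of the terminal alkyne places tin on the terminal carbon, away from the bulky quaternary centre, giving the E-alkenylstannane.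

**Step 8**
Reactants: 13 (E)-tributyl[3-methyl-3-(triethylsilyloxy)but-1-en-1-yl]stannane; 10 methyl 2-[(1R,2R)-2-formyl-1,2-dimethylcyclopentyl]acetate
Product: 16 (4aR,7aR)-4a,7a-dimethyl-1-[(E)-3-methyl-3-(triethylsilyloxy)but-1-en-1-yl]hexahydrocyclopenta[c]pyran-3(1H)-one (both C1 epimers), via vinyllithium 14 (not isolated), via lithium alkoxide 15 (not isolated)
Conditions: 13, n-BuLi, THF, −78 °C, 1 h; then 10, −78 °C → rt; aq. NH4Cl
Reagents that add atoms: none
Why: Tin–lithium exchange gives the E-alkenyllithium with retention, it adds 1,2 to the aldehyde far faster than to the ester, and the alkoxide closes onto the cis ester arm (lactonisation); the new carbinol centre is an epimer mixture that is erased by the oxidation in step 21.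

**Step 9**
Reactants: 17 o-cresol
Product: 18 2-bromo-6-methylphenol
Conditions: NBS, i-Pr2NH (10 mol %), CH2Cl2, 0 °C → rt
Reagents that add atoms: N-bromosuccinimide, O=C1CCC(=O)N1Br
Why: Amine-catalysed NBS bromination of phenols (electrophilic aromatic substitution) is ortho-selective, and C6 is the only free ortho position.

**Step 10**
Reactants: 18 2-bromo-6-methylphenol
Product: 20 2-bromo-6-methylbenzene-1,4-diol, via bromoquinone 19 (not isolated)
Conditions: K2[ON(SO3)2] (2.2 equiv), KH2PO4, H2O/acetone, 0 °C → rt; then Na2S2O4, H2O/EtOAc, rt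
Reagents that add atoms: potassium nitrosodisulfonate, [O]N(S(=O)(=O)[O-])S(=O)(=O)[O-].[K+].[K+]
Why: Teuber oxidation: two equivalents of the nitrosodisulfonate radical oxidise the 2,6-disubstituted phenol at its free para position to the p-quinone, which dithionite reduces to the hydroquinone.

**Step 11**
Reactants: 20 2-bromo-6-methylbenzene-1,4-diol
Product: 21 1-bromo-2,5-bis(methoxymethoxy)-3-methylbenzene
Conditions: NaH, MOMCl, DMF, 0 °C → rt, Ar
Reagents that add atoms: chloromethyl methyl ether, COCCl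
Why: Williamson-type O-alkylation of both phenoxides gives acetals that withstand organolithiums, ylides, SmI2 and Dess–Martin periodinane.

**Step 12**
Reactants: 21 1-bromo-2,5-bis(methoxymethoxy)-3-methylbenzene; 22 ethylene oxide
Product: 24 2-[2,5-bis(methoxymethoxy)-3-methylphenyl]ethanol, via aryllithium 23 (not isolated)
Conditions: t-BuLi (2.1 equiv), Et2O, −78 °C; then 22, −78 °C → rt; aq. NH4Cl
Reagents that add atoms: none
Why: Bromine–lithium exchange (the second equivalent of t-BuLi destroys t-BuBr) followed by SN2 opening of the epoxide by the aryllithium gives the 2-arylethanol.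

**Step 13**
Reactants: 24 2-[2,5-bis(methoxymethoxy)-3-methylphenyl]ethanol
Product: 25 1-(2-iodoethyl)-2,5-bis(methoxymethoxy)-3-methylbenzene
Conditions: I2, PPh3, imidazole, CH2Cl2, 0 °C → rt
Reagents that add atoms: iodine, II
Why: Appel-type iodination (Garegg–Samuelsson conditions) converts the primary alcohol to the iodide by SN2 under buffered conditions that spare the MOM acetals.

**Step 14**
Reactants: 25 1-(2-iodoethyl)-2,5-bis(methoxymethoxy)-3-methylbenzene
Product: 26 {2-[2,5-bis(methoxymethoxy)-3-methylphenyl]ethyl}triphenylphosphonium iodide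
Conditions: PPh3, MeCN, reflux, 36 h
Reagents that add atoms: triphenylphosphine, c1ccc(cc1)P(c1ccccc1)c1ccccc1
Why: SN2 quaternisation of triphenylphosphine by the primary iodide.

**Step 15**
Reactants: 27 hydroxyacetone
Product: 28 1-(tert-butyldimethylsilyloxy)propan-2-one
Conditions: TBSCl, imidazole, CH2Cl2, 0 °C → rt
Reagents that add atoms: tert-butyldimethylsilyl chloride, CC(C)(C)[Si](C)(C)Cl
Why: Silylation of the primary alcohol gives the α-silyloxy ketone that directs the Wittig reaction to the Z alkene.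

**Step 16**
Reactants: 26 {2-[2,5-bis(methoxymethoxy)-3-methylphenyl]ethyl}triphenylphosphonium iodide; 28 1-(tert-butyldimethylsilyloxy)propan-2-one
Product: 30 tert-butyl{[(2Z)-4-(2,5-bis(methoxymethoxy)-3-methylphenyl)-2-methylbut-2-en-1-yl]oxy}dimethylsilane, via phosphorus ylide 29 (not isolated)
Conditions: KN(SiMe3)2, THF, −78 → 0 °C; then 28, −78 °C → rt
Reagents that add atoms: none
Why: Wittig olefination of an α-alkoxy ketone with a non-stabilised, lithium-free ylide (Still's Z-selective variant) places the ylide substituent cis to the CH2O group, giving the Z-trisubstituted alkene.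

**Step 17**
Reactants: 30 tert-butyl{[(2Z)-4-(2,5-bis(methoxymethoxy)-3-methylphenyl)-2-methylbut-2-en-1-yl]oxy}dimethylsilane
Product: 31 (2Z)-4-[2,5-bis(methoxymethoxy)-3-methylphenyl]-2-methylbut-2-en-1-ol
Conditions: Bu4NF, THF, 0 °C → rt; chromatography removes the minor E isomer
Reagents that add atoms: none
Why: Fluoride-induced desilylation frees the allylic alcohol while the MOM acetals stay intact.

**Step 18**
Reactants: 31 (2Z)-4-[2,5-bis(methoxymethoxy)-3-methylphenyl]-2-methylbut-2-en-1-ol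
Product: 33 2,5-bis(methoxymethoxy)-1-methyl-3-[(2Z)-3-methyl-4-(phenylsulfonyl)but-2-en-1-yl]benzene, via allylic mesylate 32 (not isolated)
Conditions: MsCl, Et3N, CH2Cl2, −40 °C; then PhSO2Na, DMF, rt
Reagents that add atoms: sodium benzenesulfinate, [Na+].[O-]S(=O)c1ccccc1; methanesulfonyl chloride, CS(=O)(=O)Cl (its atoms stay only in 32)
Why: Mesylation and SN2 displacement by the sulfur of benzenesulfinate give the primary allylic sulfone without disturbing the double-bond geometry.

**Step 19** (fragment coupling)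
Reactants: 33 2,5-bis(methoxymethoxy)-1-methyl-3-[(2Z)-3-methyl-4-(phenylsulfonyl)but-2-en-1-yl]benzene; 16 (4aR,7aR)-4a,7a-dimethyl-1-[(E)-3-methyl-3-(triethylsilyloxy)but-1-en-1-yl]hexahydrocyclopenta[c]pyran-3(1H)-one
Product: 35 (4Z)-6-[2,5-bis(methoxymethoxy)-3-methylphenyl]-1-[(1R,2R)-2-{(E)-1-hydroxy-4-methyl-4-(triethylsilyloxy)pent-2-en-1-yl}-1,2-dimethylcyclopentyl]-4-methyl-3-(phenylsulfonyl)hex-4-en-2-one (epimers at C3 and at the carbinol), via lithiated sulfone 34 (not isolated)
Conditions: 33 (2.0 equiv; surplus recovered), n-BuLi, THF, −78 °C; then 16, −78 → −40 °C; aq. NH4Cl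
Reagents that add atoms: none
Why: Claisen-type acylation of the α-sulfonyl carbanion by the lactone carbonyl; the allylic sulfonyl anion reacts at its α-carbon with the Z geometry kept, and the expelled alkoxide becomes the free allylic alcohol.

**Step 20**
Reactants: 35 β-keto sulfone (as named in step 19)
Product: 36 (4Z)-6-[2,5-bis(methoxymethoxy)-3-methylphenyl]-1-[(1R,2R)-2-{(E)-1-hydroxy-4-methyl-4-(triethylsilyloxy)pent-2-en-1-yl}-1,2-dimethylcyclopentyl]-4-methylhex-4-en-2-one (carbinol epimers; in equilibrium with its cyclic hemiketal)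
Conditions: SmI2 (3 equiv), THF/MeOH, −78 °C
Reagents that add atoms: none
Why: Reductive desulfonylation of a β-keto sulfone by single-electron transfer from SmI2; the samarium dienolate is protonated at the α-carbon by MeOH at −78 °C, which leaves the β,γ-double bond in place with its Z geometry.

**Step 21**
Reactants: 36 hydroxy ketone (as named in step 20)
Product: 37 (E)-1-[(1R,2R)-2-{(4Z)-6-[2,5-bis(methoxymethoxy)-3-methylphenyl]-4-methyl-2-oxohex-4-en-1-yl}-1,2-dimethylcyclopentyl]-4-methyl-4-(triethylsilyloxy)pent-2-en-1-one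
Conditions: Dess–Martin periodinane, CH2Cl2, 0 °C → rt
Reagents that add atoms: none
Why: Dess–Martin oxidation of the secondary allylic alcohol (both epimers, through the open form of any hemiketal) gives the E-enone under non-basic conditions, so the β,γ-unsaturated ketone does not move into conjugation.

**Step 22**
Reactants: 37 protected diketone (as named in step 21)
Product: 38 target CNP0212540.1, 2-{(2Z)-6-[(1R,2R)-2-((E)-4-hydroxy-4-methylpent-2-enoyl)-1,2-dimethylcyclopentyl]-3-methyl-5-oxohex-2-en-1-yl}-6-methylbenzene-1,4-diol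
Conditions: HCl (0.2 M) in degassed MeOH, rt, Ar
Reagents that add atoms: none
Why: Acid-catalysed acetal exchange and silyl ether methanolysis remove both MOM groups and the triethylsilyl group; no stereocentre or double bond is involved.

## Compound list

1 | 1,2-dimethylcyclopentene | CC1=C(C)CCC1 | starting material
2 | trichloroacetyl chloride | ClC(Cl)(Cl)C(Cl)=O | starting material
3 | dichloroketene | ClC(Cl)=C=O | intermediate (not isolated)
4 | cis-7,7-dichloro-1,5-dimethylbicyclo[3.2.0]heptan-6-one (racemic; relative configuration drawn) | O=C1C(Cl)(Cl)[C@@]2(C)CCC[C@@]12C | intermediate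
5 | cis-2,2-dichloro-1,5-dimethylbicyclo[3.3.0]octan-3-one (racemic; relative configuration drawn) | O=C1C[C@]2(C)CCC[C@]2(C)C1(Cl)Cl | intermediate
6 | cis-1,5-dimethylbicyclo[3.3.0]octan-3-one (meso) | O=C1C[C@]2(C)CCC[C@]2(C)C1 | intermediate
7 | lithium (1S,5R)-1,5-dimethylbicyclo[3.3.0]oct-2-en-3-olate | [Li]OC1=C[C@]2(C)CCC[C@]2(C)C1 | intermediate (not isolated)
8 | (1S,5R)-1,5-dimethyl-3-(trimethylsilyloxy)bicyclo[3.3.0]oct-2-ene | C[Si](C)(C)OC1=C[C@]2(C)CCC[C@]2(C)C1 | intermediate
9 | 2-[(1R,2R)-2-formyl-1,2-dimethylcyclopentyl]acetic acid | OC(=O)C[C@@]1(C)CCC[C@@]1(C)C=O | intermediate (not isolated)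
10 | methyl 2-[(1R,2R)-2-formyl-1,2-dimethylcyclopentyl]acetate | COC(=O)C[C@@]1(C)CCC[C@@]1(C)C=O | intermediate
11 | 2-methylbut-3-yn-2-ol | CC(C)(O)C#C | starting material
12 | triethyl[(2-methylbut-3-yn-2-yl)oxy]silane | CC[Si](CC)(CC)OC(C)(C)C#C | intermediate
13 | (E)-tributyl[3-methyl-3-(triethylsilyloxy)but-1-en-1-yl]stannane | CCCC[Sn](CCCC)(CCCC)/C=C/C(C)(C)O[Si](CC)(CC)CC | intermediate
14 | (E)-[3-methyl-3-(triethylsilyloxy)but-1-en-1-yl]lithium | [Li]/C=C/C(C)(C)O[Si](CC)(CC)CC | intermediate (not isolated)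
15 | lithium alkoxide of methyl 2-[(1R,2R)-2-{(E)-1-hydroxy-4-methyl-4-(triethylsilyloxy)pent-2-en-1-yl}-1,2-dimethylcyclopentyl]acetate (carbinol epimers) | COC(=O)C[C@@]1(C)CCC[C@@]1(C)C(O[Li])/C=C/C(C)(C)O[Si](CC)(CC)CC | intermediate (not isolated)
16 | (4aR,7aR)-4a,7a-dimethyl-1-[(E)-3-methyl-3-(triethylsilyloxy)but-1-en-1-yl]hexahydrocyclopenta[c]pyran-3(1H)-one (C1 epimers) | O=C1C[C@@]2(C)CCC[C@@]2(C)C(/C=C/C(C)(C)O[Si](CC)(CC)CC)O1 | intermediate
17 | o-cresol | Cc1ccccc1O | starting material
18 | 2-bromo-6-methylphenol | Cc1cccc(Br)c1O | intermediate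
19 | 2-bromo-6-methyl-1,4-benzoquinone | CC1=CC(=O)C=C(Br)C1=O | intermediate (not isolated)
20 | 2-bromo-6-methylbenzene-1,4-diol | Cc1cc(O)cc(Br)c1O | intermediate
21 | 1-bromo-2,5-bis(methoxymethoxy)-3-methylbenzene | COCOc1cc(C)c(OCOC)c(Br)c1 | intermediate
22 | ethylene oxide | C1CO1 | starting material
23 | [2,5-bis(methoxymethoxy)-3-methylphenyl]lithium | COCOc1cc(C)c(OCOC)c([Li])c1 | intermediate (not isolated)
24 | 2-[2,5-bis(methoxymethoxy)-3-methylphenyl]ethanol | COCOc1cc(C)c(OCOC)c(CCO)c1 | intermediate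
25 | 1-(2-iodoethyl)-2,5-bis(methoxymethoxy)-3-methylbenzene | COCOc1cc(C)c(OCOC)c(CCI)c1 | intermediate
26 | {2-[2,5-bis(methoxymethoxy)-3-methylphenyl]ethyl}triphenylphosphonium iodide | COCOc1cc(C)c(OCOC)c(CC[P+](c2ccccc2)(c2ccccc2)c2ccccc2)c1.[I-] | intermediate
27 | hydroxyacetone | CC(=O)CO | starting material
28 | 1-(tert-butyldimethylsilyloxy)propan-2-one | CC(=O)CO[Si](C)(C)C(C)(C)C | intermediate
29 | {2-[2,5-bis(methoxymethoxy)-3-methylphenyl]ethylidene}triphenylphosphorane | COCOc1cc(C)c(OCOC)c(CC=P(c2ccccc2)(c2ccccc2)c2ccccc2)c1 | intermediate (not isolated)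
30 | tert-butyl{[(2Z)-4-(2,5-bis(methoxymethoxy)-3-methylphenyl)-2-methylbut-2-en-1-yl]oxy}dimethylsilane | C/C(=C/Cc1cc(OCOC)cc(C)c1OCOC)CO[Si](C)(C)C(C)(C)C | intermediate
31 | (2Z)-4-[2,5-bis(methoxymethoxy)-3-methylphenyl]-2-methylbut-2-en-1-ol | C/C(=C/Cc1cc(OCOC)cc(C)c1OCOC)CO | intermediate
32 | (2Z)-4-[2,5-bis(methoxymethoxy)-3-methylphenyl]-2-methylbut-2-en-1-yl methanesulfonate | C/C(=C/Cc1cc(OCOC)cc(C)c1OCOC)COS(C)(=O)=O | intermediate (not isolated)
33 | 2,5-bis(methoxymethoxy)-1-methyl-3-[(2Z)-3-methyl-4-(phenylsulfonyl)but-2-en-1-yl]benzene | C/C(=C/Cc1cc(OCOC)cc(C)c1OCOC)CS(=O)(=O)c1ccccc1 | intermediate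
34 | α-lithio derivative of sulfone 33 | C/C(=C/Cc1cc(OCOC)cc(C)c1OCOC)C([Li])S(=O)(=O)c1ccccc1 | intermediate (not isolated)
35 | (4Z)-6-[2,5-bis(methoxymethoxy)-3-methylphenyl]-1-[(1R,2R)-2-{(E)-1-hydroxy-4-methyl-4-(triethylsilyloxy)pent-2-en-1-yl}-1,2-dimethylcyclopentyl]-4-methyl-3-(phenylsulfonyl)hex-4-en-2-one (epimers at C3 and carbinol) | C/C(=C/Cc1cc(OCOC)cc(C)c1OCOC)C(S(=O)(=O)c1ccccc1)C(=O)C[C@@]1(C)CCC[C@@]1(C)C(O)/C=C/C(C)(C)O[Si](CC)(CC)CC | intermediate
36 | (4Z)-6-[2,5-bis(methoxymethoxy)-3-methylphenyl]-1-[(1R,2R)-2-{(E)-1-hydroxy-4-methyl-4-(triethylsilyloxy)pent-2-en-1-yl}-1,2-dimethylcyclopentyl]-4-methylhex-4-en-2-one (carbinol epimers) | C/C(=C/Cc1cc(OCOC)cc(C)c1OCOC)CC(=O)C[C@@]1(C)CCC[C@@]1(C)C(O)/C=C/C(C)(C)O[Si](CC)(CC)CC | intermediate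
37 | (E)-1-[(1R,2R)-2-{(4Z)-6-[2,5-bis(methoxymethoxy)-3-methylphenyl]-4-methyl-2-oxohex-4-en-1-yl}-1,2-dimethylcyclopentyl]-4-methyl-4-(triethylsilyloxy)pent-2-en-1-one | C/C(=C/Cc1cc(OCOC)cc(C)c1OCOC)CC(=O)C[C@@]1(C)CCC[C@@]1(C)C(=O)/C=C/C(C)(C)O[Si](CC)(CC)CC | intermediate
38 | CNP0212540.1, 2-{(2Z)-6-[(1R,2R)-2-((E)-4-hydroxy-4-methylpent-2-enoyl)-1,2-dimethylcyclopentyl]-3-methyl-5-oxohex-2-en-1-yl}-6-methylbenzene-1,4-diol | C/C(=C/Cc1cc(O)cc(C)c1O)CC(=O)C[C@@]1(C)CCC[C@@]1(C)C(=O)/C=C/C(C)(C)O | target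

## Totals and risk

Total step count: 22.
Longest linear sequence: 13 steps (steps 9–14 and 16–22, from o-cresol).

**Step 4 (desymmetrisation).** The enantiomeric excess may be modest for a ketone whose exo α-hydrogens sit next to angular methyl groups, and the sense of induction must be confirmed. Fallback by resolution, setting out from 6 and coming back at 9: LiN(i-Pr)2 and TMSCl (THF, −78 °C) give the racemic silyl enol ether F1. Ozonolysis with Me2S work-up gives the racemic aldehyde acid F2, which sits largely as its hydroxy lactone. Heating F2 with (1R,2S,5R)-menthol and catalytic TsOH in benzene (Dean–Stark) gives diastereomeric menthyl pseudo-esters. The one with the (4aR,7aR) core, the menthyloxy lactone F3, is separated by crystallisation or chromatography and assigned by X-ray. Hydrolysis (aq. HCl, dioxane, 60 °C) releases enantiopure aldehyde acid 9, which continues with the diazomethane stage of step 5.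

**Step 19 (sulfone acylation, together with the desulfonylation that depends on it).** Possible failures are lactone enolisation, γ-attack of the allyl anion, or erosion of the Z geometry or the β,γ position of the alkene during desulfonylation. Fallback by carbonyl allylation, setting out from 31 and 16 and coming back at 37: 31 is converted (MsCl, LiCl, 2,4,6-collidine, DMF, 0 °C) into the (Z)-allylic chloride F4. Lactone 16 is reduced (i-Bu2AlH, CH2Cl2, −78 °C) to the lactol F5. F4 and freshly prepared reactive barium (THF, −78 °C) give the allylbarium chloride F6. This reagent is known to react at its α-carbon with retention of geometry. Two equivalents are used: the first opens F5 to its hydroxy aldehyde form and the second adds to the aldehyde, giving the diol F7. Dess–Martin oxidation of both secondary alcohols of F7 gives diketone 37 directly, so steps 20 and 21 are bypassed.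

**Step 22 (acidic global deprotection).** The product carries a β,γ-unsaturated ketone, a 1,5-diketone, a tertiary allylic alcohol and an ortho-prenyl-type hydroquinone, so acid could cause conjugation, aldol closure or chroman formation. Fallback by oxidative unmasking, setting out from 37 and coming back at 38: HF·pyridine (THF/pyridine, 0 °C) removes the silyl group to give the tertiary alcohol F8. (NH4)2Ce(NO3)6 (MeCN/H2O, 0 °C, minutes) oxidises the bis(methoxymethyl) hydroquinone ether directly to the benzoquinone F9. Shaking with aqueous Na2S2O4 reduces F9 to hydroquinone 38.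

## Further compounds

F1 | step 4 | (1RS,5SR)-1,5-dimethyl-3-(trimethylsilyloxy)bicyclo[3.3.0]oct-2-ene (racemic; relative configuration drawn) | C[Si](C)(C)OC1=C[C@]2(C)CCC[C@]2(C)C1
F2 | step 4 | 2-[(1RS,2RS)-2-formyl-1,2-dimethylcyclopentyl]acetic acid (racemic; relative configuration drawn) | OC(=O)C[C@@]1(C)CCC[C@@]1(C)C=O
F3 | step 4 | (4aR,7aR)-4a,7a-dimethyl-1-[(1R,2S,5R)-menthyloxy]hexahydrocyclopenta[c]pyran-3(1H)-one | CC(C)[C@@H]1CC[C@@H](C)C[C@H]1OC1OC(=O)C[C@@]2(C)CCC[C@@]12C
F4 | step 19 | 1-[(2Z)-4-chloro-3-methylbut-2-en-1-yl]-2,5-bis(methoxymethoxy)-3-methylbenzene | C/C(=C/Cc1cc(OCOC)cc(C)c1OCOC)CCl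
F5 | step 19 | (4aR,7aR)-4a,7a-dimethyl-1-[(E)-3-methyl-3-(triethylsilyloxy)but-1-en-1-yl]octahydrocyclopenta[c]pyran-3-ol | OC1C[C@@]2(C)CCC[C@@]2(C)C(/C=C/C(C)(C)O[Si](CC)(CC)CC)O1
F6 | step 19 | [(2Z)-4-(2,5-bis(methoxymethoxy)-3-methylphenyl)-2-methylbut-2-en-1-yl]barium chloride | C/C(=C/Cc1cc(OCOC)cc(C)c1OCOC)C[Ba]Cl
F7 | step 19 | (4Z)-6-[2,5-bis(methoxymethoxy)-3-methylphenyl]-1-[(1R,2R)-2-{(E)-1-hydroxy-4-methyl-4-(triethylsilyloxy)pent-2-en-1-yl}-1,2-dimethylcyclopentyl]-4-methylhex-4-en-2-ol | C/C(=C/Cc1cc(OCOC)cc(C)c1OCOC)CC(O)C[C@@]1(C)CCC[C@@]1(C)C(O)/C=C/C(C)(C)O[Si](CC)(CC)CC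
F8 | step 22 | (E)-1-[(1R,2R)-2-{(4Z)-6-[2,5-bis(methoxymethoxy)-3-methylphenyl]-4-methyl-2-oxohex-4-en-1-yl}-1,2-dimethylcyclopentyl]-4-hydroxy-4-methylpent-2-en-1-one | C/C(=C/Cc1cc(OCOC)cc(C)c1OCOC)CC(=O)C[C@@]1(C)CCC[C@@]1(C)C(=O)/C=C/C(C)(C)O
F9 | step 22 | 2-{(2Z)-6-[(1R,2R)-2-((E)-4-hydroxy-4-methylpent-2-enoyl)-1,2-dimethylcyclopentyl]-3-methyl-5-oxohex-2-en-1-yl}-6-methyl-1,4-benzoquinone | C/C(=C/CC1=CC(=O)C=C(C)C1=O)CC(=O)C[C@@]1(C)CCC[C@@]1(C)C(=O)/C=C/C(C)(C)O
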